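Late in the delta run, between 25.0 h and 40.0 h, the target went from 6.3% to 6.5% while the starting material fell from 14.5% to 6.9%, so I took the late target of a run as its yield and asked what orders the yields of these flasks.

| setting | delta | zeta | alpha | cedar | elm |
|---|---|---|---|---|---|
| starting material | 10 mM | 10 mM | 6.4 mM | 10 mM | 5.0 mM |
| enzyme | 1.1 µM | 4.2 µM | 4.7 µM | 4.7 µM | 1.2 µM |
| remark | run made earlier | run made earlier | run made earlier |  |  |
| time |  |  |  | 40 h | 60 h |

| run | time / h | target / % | starting material / % |
|---|---|---|---|
| delta | 5.00 | 2.5 | 42.3 |
| delta | 15.0 | 5.9 | 20.1 |
| delta | 25.0 | 6.3 | 14.5 |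
| delta | 40.0 | 6.5 | 6.9 |
| zeta | 10.0 | 11.3 | 23.3 |
| zeta | 20.0 | 14.5 | 12.6 |
| zeta | 30.0 | 14.3 | 7.1 |
| zeta | 40.0 | 17.1 | 8.9 |
| alpha | 10.0 | 14.5 | 31.8 |
| alpha | 20.0 | 19.3 | 18.6 |
| alpha | 30.0 | 17.0 | 12.4 |
| alpha | 40.0 | 20.3 | 9.7 |

(scatter of a reading: 1 percentage point)

- the winner by amount of target, in percent of the starting material charged; "neither" if no more than 2 percentage points parts them (cedar / elm / neither)
- how much target is there at the end, in percent of the starting material charged: cedar
- how much target is there at the end, in percent of the starting material charged: elm

- the numbers in the tables scatter with a standard deviation of 1 percentage point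

The starting material looked as if it were lost in pairs: the reciprocal of its remaining fraction, less one, stood 1.45 times higher at the last reading of delta than of alpha, against 1.56 for charge times time, although alpha held 4.27 times the enzyme of delta. So I wrote the side loss as the square of the starting material and the making of target as enzyme times starting material. Dividing one rate by the other removes time and leaves a selectivity factor that goes with enzyme over starting material. I therefore carried ρ, the enzyme charged as a share of the starting material charged, which is 0.0470% in cedar and 0.0240% in elm. I assumed that the enzyme is also lost in pairs, since the yield at a given charge times time then lies on one curve of ρ.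

The mean of each run's readings after its first gave 6.23% for delta at ρ = 0.0110%, 15.3% for zeta at 0.0420%, and 18.9% for alpha at 0.0734%. On logarithmic axes the slope was 0.670 from delta to zeta and 0.375 from zeta to alpha. Stepping along these slopes gave 16.0% for cedar and 10.5% for elm, a gap of 5.5 points, wider than the margin.

The weak link was elm, with half the charge of cedar and a longer time. But under loss in pairs the clock at a given ρ is charge times time, and the end of elm stands at 1.17 of the last alpha reading and 0.750 of the last delta reading, inside the stretch already read, so I kept my numbers.

The forecast, on the ground that “the enzyme is losing activity”, named cedar with 18% for cedar, above my figure, and 9.5% for elm, below mine.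

Cedar gave 16.9% at 40 h and elm 11.1% at 60 h, so the winner was cedar.

    starting material + enzyme ⇌ complex (K = 50.0 M⁻¹, k = 470 M⁻¹ s⁻¹)
    complex → enzyme + target (k = 0.0580 s⁻¹)
    2 enzyme → spent catalyst A (k = 5.70 M⁻¹ s⁻¹)
    enzyme → spent catalyst B (k = 2.60 × 10⁻⁸ s⁻¹)
    2 starting material → homo dimer (k = 0.00360 M⁻¹ s⁻¹)

Neither flask had come to rest: at its asked time cedar held 6.81% of its starting material and 12.9% of its enzyme free, and elm 9.60% and 26.8%. Ten times the time took the starting material down to 0.711% in cedar and 0.978% in elm. Elm, the flask with the smaller ρ, had more still to add: cedar rose by 1.6 points to 18.5%, and elm rose by 2 points to 13.0%.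

The runs come from a simulation for an exercise.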